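**Retrosynthetic overview**

- The target is an ent-labdane (labdane numbering): C19 acid and C18 methyl on C4, C20 methyl on C10, C17 methylene on C8, and a C11–C15 chain on C9 that ends in the (R)-2-methylbutanoate. Disconnected first are the O15 ester, the C8=C17 alkene (from a C8 ketone), the C18 methyl (from the equatorial ester of a C4 malonate) and C11–C12 (Wittig at a C11 aldehyde).
- Feature on which the plan rests: rings A and B share the bond C5–C10, and quaternary C10 sits next to C9. This pair maps onto a trisubstituted (E)-C9=C10 enoyl imide facing a C5=C6–C7=C8 1-silyloxydiene, the two joined through C4 (malonate carbon), C3, C2 and C1.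
- One intramolecular Diels–Alder reaction of this achiral triene forms C5–C10 and C8–C9 and closes both rings together: ring B as the cyclohexene, ring A through the fusion bond. A chiral divalent-copper bis(oxazoline) Lewis acid supplies the absolute configuration, and the C8 silyloxy group later delivers C17.
- The triene is built from dimethyl allylmalonate and an iodo enoyl imide (from 5-chloropentan-2-one), then cross-metathesis to an enal and silyl dienol ether formation, which fixes the (1E,3E) diene. C13 comes from the 4-methyl half ester of (S)-methylsuccinic acid, the acyl group from (R)-2-methylbutanoic acid.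

Key step: step 8

Remark: labdane numbering is used for every bicyclic compound, and the 4-methyl half ester of (S)-methylsuccinic acid is taken as the purchased form of that acid.

**Route**

Step 1
Reactants: 1 5-chloropentan-2-one
Product: 2 ethyl (E)-6-chloro-3-methylhex-2-enoate
Conditions: (EtO)2P(O)CH2CO2Et, NaH, THF, 0 °C → 50 °C; chromatography to remove the (Z)-isomer
Reagents that add atoms: triethyl phosphonoacetate, CCOC(=O)CP(=O)(OCC)OCC
Why: Horner–Wadsworth–Emmons olefination of the methyl ketone gives mainly the (E)-trisubstituted enoate, the minor (Z)-isomer is removed on silica, and the weakly basic stabilised anion should leave the γ-chloro ketone uncyclised.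

Step 2
Reactants: 2 ethyl (E)-6-chloro-3-methylhex-2-enoate
Product: 3 (E)-6-chloro-3-methylhex-2-enoic acid
Conditions: LiOH, THF/MeOH/H2O, rt; then aq. HCl
Reagents that add atoms: lithium hydroxide, [Li+].[OH-]
Why: Saponification of the unhindered ethyl ester at room temperature leaves the primary chloride and the alkene geometry untouched.

Step 3
Reactants: 3 (E)-6-chloro-3-methylhex-2-enoic acid
Product: 5 3-[(E)-6-chloro-3-methylhex-2-enoyl]oxazolidin-2-one, via mixed pivalic anhydride 4 (not isolated)
Conditions: t-BuCOCl, Et3N, THF, −20 °C; then oxazolidin-2-one, LiCl, rt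
Reagents that add atoms: oxazolidin-2-one, O=C1NCCO1; pivaloyl chloride, CC(C)(C)C(Cl)=O (its acyl group is held only in 4)
Why: Mixed-anhydride activation followed by LiCl-assisted N-acylation is the standard imide synthesis, with attack at the less hindered enoyl carbonyl and no migration of the conjugated (E)-alkene.

Step 4
Reactants: 5 3-[(E)-6-chloro-3-methylhex-2-enoyl]oxazolidin-2-one
Product: 6 3-[(E)-6-iodo-3-methylhex-2-enoyl]oxazolidin-2-one
Conditions: NaI, acetone, reflux
Reagents that add atoms: sodium iodide, [Na+].[I-]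
Why: Finkelstein exchange (SN2), driven by precipitation of NaCl, turns the primary chloride into the more reactive iodide without touching the imide.

Step 5
Reactants: 6 3-[(E)-6-iodo-3-methylhex-2-enoyl]oxazolidin-2-one; 7 dimethyl allylmalonate
Product: 9 dimethyl 2-allyl-2-[(E)-4-methyl-6-oxo-6-(2-oxooxazolidin-3-yl)hex-4-enyl]malonate, via sodium malonate enolate 8 (not isolated)
Conditions: NaH, THF/DMF, 0 °C; then 6, rt
Reagents that add atoms: none
Why: Malonate alkylation (SN2) of the soft enolate at the primary iodide should be faster than conjugate addition to the β,β-disubstituted enoyl imide, and it creates the quaternary carbon that becomes C4.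

Step 6
Reactants: 9 dimethyl 2-allyl-2-[(E)-4-methyl-6-oxo-6-(2-oxooxazolidin-3-yl)hex-4-enyl]malonate
Product: 10 dimethyl 2-[(E)-4-oxobut-2-enyl]-2-[(E)-4-methyl-6-oxo-6-(2-oxooxazolidin-3-yl)hex-4-enyl]malonate
Conditions: crotonaldehyde (5 equiv), second-generation Hoveyda–Grubbs catalyst RuCl2(H2IMes)(=CH-C6H4-2-O-i-Pr) (5 mol%), CH2Cl2, 40 °C
Reagents that add atoms: (E)-crotonaldehyde, C/C=C/C=O
Why: Olefin cross-metathesis of the monosubstituted allyl alkene with excess crotonaldehyde gives the (E)-enal, while the trisubstituted, electron-poor enoyl imide alkene is inert to the ruthenium carbene.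

Step 7
Reactants: 10 dimethyl 2-[(E)-4-oxobut-2-enyl]-2-[(E)-4-methyl-6-oxo-6-(2-oxooxazolidin-3-yl)hex-4-enyl]malonate
Product: 11 dimethyl 2-[(1E,3E)-4-(tert-butyldimethylsilyloxy)buta-1,3-dienyl]-2-[(E)-4-methyl-6-oxo-6-(2-oxooxazolidin-3-yl)hex-4-enyl]malonate
Conditions: TBSOTf, Et3N, CH2Cl2, −78 → 0 °C
Reagents that add atoms: tert-butyldimethylsilyl triflate, CC(C)(C)[Si](C)(C)OS(=O)(=O)C(F)(F)F
Why: Silyl dienol ether formation (O-silylation of the enal, then γ-deprotonation) gives the 1-silyloxydiene, (1E) from the s-trans enal and (3E) because the quaternary malonate carbon avoids allylic strain, and the aldehyde reacts far faster than the imide.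

Step 8
Reactants: 11 dimethyl 2-[(1E,3E)-4-(tert-butyldimethylsilyloxy)buta-1,3-dienyl]-2-[(E)-4-methyl-6-oxo-6-(2-oxooxazolidin-3-yl)hex-4-enyl]malonate
Product: 12 trans-fused Δ6-octalin imide (5S,8R,9S,10R): C4 bis(methoxycarbonyl), C8 OTBS, C9 (2-oxooxazolidin-3-yl)carbonyl, C10 methyl; H5 trans to C20, C11 and O8 cis to C20
Conditions: [Cu((S,S)-t-Bu-box)](SbF6)2 (10 mol%; from CuCl2, 2,2′-isopropylidenebis[(4S)-4-tert-butyl-2-oxazoline] and AgSbF6), CH2Cl2, −20 °C → rt
Reagents that add atoms: none
Why: Proposed new method: the closest known reaction type is the [Cu(t-Bu-box)](SbF6)2-catalysed intramolecular Diels–Alder reaction of trienimides whose dienophile carries one β-substituent, and the extension is a β,β-disubstituted enoyl imide that creates quaternary C10; two-point chelation of the imide carbonyls to square-planar divalent copper holds the enoyl unit s-cis and lowers its LUMO, the 1-silyloxydiene has its largest HOMO coefficient at C5, and a concerted but asynchronous [4+2] addition therefore starts with C5–C10 and ends with C8–C9, the silyloxy carbon finishing next to the acyl-bearing carbon. Ring B closes as the new cyclohexene of the cycloaddition, and ring A closes as a six-membered carbocycle through the fusion bond C5–C10, its C4–C3–C2–C1 tether folding as a chair that the gem-diester at C4 favours. The tether lies exo (anti to the diene) and the C20 methyl endo, which gives the trans relation of H5 and C20; the (E)-alkene geometry is transferred suprafacially, so the acyl carbon C11 ends cis to C20, and the endo position of the chelated carbonyl over the (E,E)-diene puts O8 cis to C11. Because the triene has no stereocentre, the absolute configuration rests on the ligand: in the square-planar chelate the tert-butyl group of the (S,S)-ligand covers the Si face of C9, C8 bonds to its Re face and the (5S,8R,9S,10R) adduct should result, the (R,R)-ligand being used instead should the sense prove reversed. The step needs endo, trans-fused diastereoselection and a catalysed path that outruns silyl loss; the (E)-dienophile, the (1E,3E)-diene, the non-coordinating SbF6 counter-ion and the low temperature are chosen to secure them.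

Step 9
Reactants: 12 trans-fused Δ6-octalin imide
Product: 13 C11 primary alcohol (C9–CH2OH; ring stereocentres as in 12)
Conditions: LiBH4, H2O (1 equiv), Et2O, 0 °C
Reagents that add atoms: none
Why: Reductive cleavage of the N-acyl oxazolidinone by LiBH4 occurs at the activated exocyclic carbonyl faster than reduction of the hindered quaternary methyl esters, and C9 is not touched.

Step 10
Reactants: 13 C11 primary alcohol
Product: 14 C11 aldehyde (C9–CHO; ring stereocentres as in 12)
Conditions: Dess–Martin periodinane, NaHCO3, CH2Cl2, 0 °C → rt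
Reagents that add atoms: none
Why: Dess–Martin oxidation under bicarbonate buffer gives the aldehyde without epimerising C9 or eliminating the β-silyloxy group.

Step 11
Reactants: 15 (S)-4-methoxy-2-methyl-4-oxobutanoic acid (4-methyl hydrogen (S)-2-methylsuccinate)
Product: 16 methyl (S)-4-hydroxy-3-methylbutanoate
Conditions: BH3·SMe2, THF, −10 °C → rt; MeOH quench
Reagents that add atoms: none
Why: Borane reduces the free carboxylic acid through its acyloxyborane much faster than the methyl ester, and the stereocentre is not enolised.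

Step 12
Reactants: 16 methyl (S)-4-hydroxy-3-methylbutanoate
Product: 17 methyl (S)-4-iodo-3-methylbutanoate
Conditions: I2, PPh3, imidazole, CH2Cl2, 0 °C → rt
Reagents that add atoms: iodine, [I][I]
Why: Appel-type iodination (SN2 at the primary carbinol) under non-acidic conditions avoids lactonisation of the γ-hydroxy ester and leaves the stereocentre alone.

Step 13
Reactants: 17 methyl (S)-4-iodo-3-methylbutanoate
Product: 18 (S)-4-iodo-3-methylbutan-1-ol
Conditions: i-Bu2AlH (2.3 equiv), CH2Cl2, −78 → −20 °C; aq. potassium sodium tartrate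
Reagents that add atoms: none
Why: Ester reduction by the electrophilic aluminium hydride gives the primary alcohol at low temperature, and the alkyl iodide is inert to this reagent.

Step 14
Reactants: 18 (S)-4-iodo-3-methylbutan-1-ol
Product: 19 (S)-tert-butyl(4-iodo-3-methylbutoxy)diphenylsilane
Conditions: TBDPSCl, imidazole, CH2Cl2, 0 °C → rt
Reagents that add atoms: tert-butylchlorodiphenylsilane, CC(C)(C)[Si](Cl)(c1ccccc1)c1ccccc1
Why: Silylation of the primary alcohol under mild base is faster than cyclisation to the tetrahydrofuran and installs a group that later outlasts the ring-B TBS ether.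

Step 15
Reactants: 19 (S)-tert-butyl(4-iodo-3-methylbutoxy)diphenylsilane
Product: 20 [(S)-4-(tert-butyldiphenylsilyloxy)-2-methylbutyl]triphenylphosphonium iodide
Conditions: PPh3, MeCN, reflux
Reagents that add atoms: triphenylphosphine, c1ccc(cc1)P(c1ccccc1)c1ccccc1
Why: SN2 quaternisation of triphenylphosphine by the β-branched primary iodide on prolonged heating gives the salt, the stereocentre lying one carbon from the reacting centre.

Step 16
Reactants: 14 C11 aldehyde; 20 [(S)-4-(tert-butyldiphenylsilyloxy)-2-methylbutyl]triphenylphosphonium iodide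
Product: 22 (Z)-C11=C12 alkene carrying the full C11–C15 chain (O15 as TBDPS ether; C6=C7 and C8–OTBS retained), via phosphorus ylide 21 (not isolated)
Conditions: NaN(SiMe3)2, THF, −78 → 0 °C; then 14, −78 °C → rt
Reagents that add atoms: none
Why: Wittig olefination with the non-stabilised ylide should outpace enolisation of the aldehyde; C13 is not acidic and is carried unchanged, and the (Z) geometry is of no consequence because the alkene is reduced next.

Step 17
Reactants: 22 (Z)-C11=C12 alkene
Product: 23 saturated diester (C4 bis(methoxycarbonyl), C8 OTBS, O15 TBDPS)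
Conditions: H2 (1 atm), PtO2, EtOAc, rt
Reagents that add atoms: none
Why: Heterogeneous hydrogenation saturates C6=C7 and C11=C12, and platinum is preferred to palladium because it causes little double-bond migration (which would scramble C13 through a C12=C13 isomer) and little hydrogenolysis of the allylic silyl ether.

Step 18
Reactants: 23 saturated diester
Product: 24 C18 alcohol (equatorial CH2OH and axial CO2Me on C4)
Conditions: LiAlH(Ot-Bu)3 (4 equiv), THF, 0 °C → reflux
Reagents that add atoms: none
Why: Mono-reduction of a gem-diester by the bulky alkoxyaluminium hydride stops at the β-hydroxy ester because the alkoxyaluminate deactivates the second ester, and the equatorial ester should react because the axial one is screened by the syn-axial C20 methyl, which sets C4.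

Step 19
Reactants: 24 C18 alcohol
Product: 25 C18 O-(imidazol-1-ylthiocarbonyl) derivative
Conditions: 1,1′-thiocarbonyldiimidazole, DMAP (cat.), ClCH2CH2Cl, reflux
Reagents that add atoms: 1,1′-thiocarbonyldiimidazole, S=C(n1ccnc1)n1ccnc1
Why: Thioacylation of the neopentyl primary alcohol under neutral conditions (first half of the Barton–McCombie deoxygenation) avoids an alkoxide and so avoids retro-aldol loss of formaldehyde from the β-hydroxy ester.

Step 20
Reactants: 25 C18 O-(imidazol-1-ylthiocarbonyl) derivative
Product: 26 C18 methyl compound (C4: equatorial CH3, axial CO2Me; C8 OTBS; O15 TBDPS)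
Conditions: Bu3SnH, AIBN (cat.), toluene, reflux
Reagents that add atoms: none
Why: Barton–McCombie radical deoxygenation: the stannyl radical adds to the thiocarbonyl, the C18–O bond fragments at reflux and the primary radical takes hydrogen from Bu3SnH, with esters and silyl ethers untouched.

Step 21
Reactants: 26 C18 methyl compound
Product: 27 C8 alcohol (axial OH; O15 TBDPS kept)
Conditions: HF·pyridine, pyridine, THF, 0 °C → rt
Reagents that add atoms: none
Why: Selective desilylation: buffered HF removes the secondary TBS ether while the bulkier, more acid-stable primary TBDPS ether survives.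

Step 22
Reactants: 27 C8 alcohol
Product: 28 C8 ketone
Conditions: Dess–Martin periodinane, NaHCO3, CH2Cl2, rt
Reagents that add atoms: none
Why: Dess–Martin oxidation of the hindered axial alcohol gives the ketone, and C9 keeps its equatorial chain, the thermodynamically preferred arrangement even if the ketone enolises.

Step 23
Reactants: 28 C8 ketone
Product: 29 methyl 15-(tert-butyldiphenylsilyloxy)labd-8(17)-en-19-oate (configuration as in 34)
Conditions: Ph3PCH3Br, KOt-Bu, toluene, rt → 70 °C
Reagents that add atoms: methyltriphenylphosphonium bromide, [Br-].C[P+](c1ccccc1)(c1ccccc1)c1ccccc1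
Why: Wittig methylenation with excess Ph3P=CH2 is the standard way to install the 8(17)-exocyclic alkene of labdanes; the axial neopentyl ester does not react and C9 stays equatorial.

Step 24
Reactants: 29 methyl 15-(tert-butyldiphenylsilyloxy)labd-8(17)-en-19-oate
Product: 30 methyl 15-hydroxylabd-8(17)-en-19-oate
Conditions: Bu4NF, THF, rt
Reagents that add atoms: none
Why: Fluoride-induced desilylation cleaves the TBDPS ether, and the hindered methyl ester and the exocyclic alkene are inert.

Step 25
Reactants: 30 methyl 15-hydroxylabd-8(17)-en-19-oate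
Product: 31 15-hydroxylabd-8(17)-en-19-oic acid
Conditions: NaSEt, DMF, 100 °C; then cold dilute HCl
Reagents that add atoms: none
Why: The axial C19 ester resists attack at its carbonyl, so it is cleaved by SN2 O-demethylation with thiolate in a dipolar aprotic solvent, non-acidic conditions that do not isomerise the exocyclic alkene.

Step 26
Reactants: 32 (R)-2-methylbutanoic acid
Product: 33 (R)-2-methylbutanoyl chloride
Conditions: (COCl)2, DMF (cat.), CH2Cl2, 0 °C → rt; concentrate
Reagents that add atoms: oxalyl chloride, O=C(Cl)C(Cl)=O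
Why: Vilsmeier-type activation gives the acid chloride without base, so no ketene forms and the α-stereocentre is retained.

Step 27
Reactants: 31 15-hydroxylabd-8(17)-en-19-oic acid; 33 (R)-2-methylbutanoyl chloride
Product: 34 (4R,5S,9R,10S,13R)-15-[(2R)-2-methylbutanoyloxy]labd-8(17)-en-19-oic acid (CNP0109063.1)
Conditions: pyridine, DMAP (cat.), CH2Cl2, 0 °C; then aq. NaHCO3, mild acidification
Reagents that add atoms: none
Why: Pyridine/DMAP-mediated O-acylation of the primary alcohol; the hindered tertiary C19 acid can at most form a mixed anhydride that the bicarbonate work-up hydrolyses back, and the weak base at 0 °C avoids ketene formation, so the (R)-centre is kept.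

**Compound list**

1 | 5-chloropentan-2-one | CC(=O)CCCCl | starting material
2 | ethyl (E)-6-chloro-3-methylhex-2-enoate | CCOC(=O)/C=C(\C)CCCCl | intermediate
3 | (E)-6-chloro-3-methylhex-2-enoic acid | OC(=O)/C=C(\C)CCCCl | intermediate
4 | (E)-6-chloro-3-methylhex-2-enoic pivalic anhydride | CC(C)(C)C(=O)OC(=O)/C=C(\C)CCCCl | intermediate (not isolated)
5 | 3-[(E)-6-chloro-3-methylhex-2-enoyl]oxazolidin-2-one | O=C(/C=C(\C)CCCCl)N1CCOC1=O | intermediate
6 | 3-[(E)-6-iodo-3-methylhex-2-enoyl]oxazolidin-2-one | O=C(/C=C(\C)CCCI)N1CCOC1=O | intermediate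
7 | dimethyl allylmalonate | C=CCC(C(=O)OC)C(=O)OC | starting material
8 | sodium enolate of dimethyl allylmalonate | [Na+].C=CC[C-](C(=O)OC)C(=O)OC | intermediate (not isolated)
9 | dimethyl 2-allyl-2-[(E)-4-methyl-6-oxo-6-(2-oxooxazolidin-3-yl)hex-4-enyl]malonate | C=CCC(CCC/C(C)=C/C(=O)N1CCOC1=O)(C(=O)OC)C(=O)OC | intermediate
10 | dimethyl 2-[(E)-4-oxobut-2-enyl]-2-[(E)-4-methyl-6-oxo-6-(2-oxooxazolidin-3-yl)hex-4-enyl]malonate | O=C/C=C/CC(CCC/C(C)=C/C(=O)N1CCOC1=O)(C(=O)OC)C(=O)OC | intermediate
11 | dimethyl 2-[(1E,3E)-4-(tert-butyldimethylsilyloxy)buta-1,3-dienyl]-2-[(E)-4-methyl-6-oxo-6-(2-oxooxazolidin-3-yl)hex-4-enyl]malonate | COC(=O)C(/C=C/C=C/O[Si](C)(C)C(C)(C)C)(CCC/C(C)=C/C(=O)N1CCOC1=O)C(=O)OC | intermediate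
12 | (5S,8R,9S,10R) trans-fused Δ6-octalin imide: C4 bis(methoxycarbonyl), C8 OTBS, C9 (2-oxooxazolidin-3-yl)carbonyl, C10 methyl | CC(C)(C)[Si](C)(C)O[C@@H]1C=C[C@H]2[C@@](C)(CCCC2(C(=O)OC)C(=O)OC)[C@@H]1C(=O)N3CCOC3=O | intermediate
13 | C11 primary alcohol of 12 (C9–CH2OH) | CC(C)(C)[Si](C)(C)O[C@@H]1C=C[C@H]2[C@@](C)(CCCC2(C(=O)OC)C(=O)OC)[C@@H]1CO | intermediate
14 | C11 aldehyde (C9–CHO) | CC(C)(C)[Si](C)(C)O[C@@H]1C=C[C@H]2[C@@](C)(CCCC2(C(=O)OC)C(=O)OC)[C@@H]1C=O | intermediate
15 | (S)-4-methoxy-2-methyl-4-oxobutanoic acid | OC(=O)[C@@H](C)CC(=O)OC | starting material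
16 | methyl (S)-4-hydroxy-3-methylbutanoate | OC[C@@H](C)CC(=O)OC | intermediate
17 | methyl (S)-4-iodo-3-methylbutanoate | IC[C@@H](C)CC(=O)OC | intermediate
18 | (S)-4-iodo-3-methylbutan-1-ol | IC[C@@H](C)CCO | intermediate
19 | (S)-tert-butyl(4-iodo-3-methylbutoxy)diphenylsilane | IC[C@@H](C)CCO[Si](c1ccccc1)(c2ccccc2)C(C)(C)C | intermediate
20 | [(S)-4-(tert-butyldiphenylsilyloxy)-2-methylbutyl]triphenylphosphonium iodide | [I-].c1ccccc1[P+](c2ccccc2)(c3ccccc3)C[C@@H](C)CCO[Si](c4ccccc4)(c5ccccc5)C(C)(C)C | intermediate
21 | ylide of 20, [(S)-4-(tert-butyldiphenylsilyloxy)-2-methylbutylidene]triphenylphosphorane | c1ccccc1P(c2ccccc2)(c3ccccc3)=C[C@@H](C)CCO[Si](c4ccccc4)(c5ccccc5)C(C)(C)C | intermediate (not isolated)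
22 | (Z)-C11=C12 alkene: Δ6-octalin diester with C8 OTBS and the C11–C15 chain, O15 TBDPS | CC(C)(C)[Si](C)(C)O[C@@H]1C=C[C@H]2[C@@](C)(CCCC2(C(=O)OC)C(=O)OC)[C@@H]1/C=C\[C@@H](C)CCO[Si](c3ccccc3)(c4ccccc4)C(C)(C)C | intermediate
23 | saturated decalin diester: C4 bis(methoxycarbonyl), C8 OTBS, O15 TBDPS | CC(C)(C)[Si](C)(C)O[C@@H]1CC[C@H]2[C@@](C)(CCCC2(C(=O)OC)C(=O)OC)[C@@H]1CC[C@@H](C)CCO[Si](c3ccccc3)(c4ccccc4)C(C)(C)C | intermediate
24 | C18 alcohol: C4 equatorial CH2OH, axial CO2Me | CC(C)(C)[Si](C)(C)O[C@@H]1CC[C@H]2[C@@](C)(CCC[C@@]2(CO)C(=O)OC)[C@@H]1CC[C@@H](C)CCO[Si](c3ccccc3)(c4ccccc4)C(C)(C)C | intermediate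
25 | C18 O-(imidazol-1-ylthiocarbonyl) derivative of 24 | CC(C)(C)[Si](C)(C)O[C@@H]1CC[C@H]2[C@@](C)(CCC[C@@]2(COC(=S)n3ccnc3)C(=O)OC)[C@@H]1CC[C@@H](C)CCO[Si](c4ccccc4)(c5ccccc5)C(C)(C)C | intermediate
26 | methyl 8-(tert-butyldimethylsilyloxy)-15-(tert-butyldiphenylsilyloxy)labdan-19-oate (17-nor; C18 methyl in place) | CC(C)(C)[Si](C)(C)O[C@@H]1CC[C@H]2[C@@](C)(CCC[C@@]2(C)C(=O)OC)[C@@H]1CC[C@@H](C)CCO[Si](c3ccccc3)(c4ccccc4)C(C)(C)C | intermediate
27 | C8 alcohol (axial OH), O15 TBDPS | O[C@@H]1CC[C@H]2[C@@](C)(CCC[C@@]2(C)C(=O)OC)[C@@H]1CC[C@@H](C)CCO[Si](c3ccccc3)(c4ccccc4)C(C)(C)C | intermediate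
28 | C8 ketone, O15 TBDPS | O=C1CC[C@H]2[C@@](C)(CCC[C@@]2(C)C(=O)OC)[C@@H]1CC[C@@H](C)CCO[Si](c3ccccc3)(c4ccccc4)C(C)(C)C | intermediate
29 | methyl 15-(tert-butyldiphenylsilyloxy)labd-8(17)-en-19-oate | C=C1CC[C@H]2[C@@](C)(CCC[C@@]2(C)C(=O)OC)[C@@H]1CC[C@@H](C)CCO[Si](c3ccccc3)(c4ccccc4)C(C)(C)C | intermediate
30 | methyl 15-hydroxylabd-8(17)-en-19-oate | C=C1CC[C@H]2[C@@](C)(CCC[C@@]2(C)C(=O)OC)[C@@H]1CC[C@@H](C)CCO | intermediate
31 | 15-hydroxylabd-8(17)-en-19-oic acid | C=C1CC[C@H]2[C@@](C)(CCC[C@@]2(C)C(=O)O)[C@@H]1CC[C@@H](C)CCO | intermediate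
32 | (R)-2-methylbutanoic acid | CC[C@@H](C)C(=O)O | starting material
33 | (R)-2-methylbutanoyl chloride | CC[C@@H](C)C(Cl)=O | intermediate
34 | (4R,5S,9R,10S,13R)-15-[(2R)-2-methylbutanoyloxy]labd-8(17)-en-19-oic acid | C=C1CC[C@H]2[C@@](C)(CCC[C@@]2(C)C(=O)O)[C@@H]1CC[C@@H](C)CCOC(=O)[C@H](C)CC | target

**Step count and risk**

Total steps: 27. Longest linear sequence: 21 steps (steps 1–10, 16–25 and 27).

Most likely to fail:

1. Step 8 (the key cycloaddition). The doubly β-substituted enoyl imide is a reluctant dienophile and the malonate can tie up the copper centre, so the reaction may stall. The catalyst may also discriminate the two faces of C9 less well than with simpler imides, or the Lewis acid may strip or eliminate the silyl dienol ether before ring closure. The C8 configuration is of no consequence, and a wrong C9 epimer could be equilibrated at aldehyde 14 towards the equatorial, desired one; the real exposure is conversion and enantioselectivity.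
Fallback (known chemistry, a covalently bound controller in place of the catalyst): setting out from acid 3, the mixed pivalic anhydride is coupled with (R)-4-benzyloxazolidin-2-one to give the chloro imide F1. This is carried through the same Finkelstein exchange to the iodo imide F2, the same alkylation of 7 to the allyl malonate F3, the same cross-metathesis to the enal F4 and the same silylation to the auxiliary triene F5. Ring closure is then promoted by Me2AlCl (1.4 equiv, CH2Cl2, −30 °C), the established activator for auxiliary-controlled Diels–Alder reactions of N-enoyl oxazolidinones, or simply by heating in toluene. In the aluminium chelate the benzyl group covers the Si face of C9, which should give the auxiliary adduct F6. Because the stereoisomers are now diastereomers they are separated on silica. LiBH4/H2O as in step 9 removes the auxiliary, and the route is rejoined at alcohol 13.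

2. Step 18 (differentiation of the two esters). Hydride delivery may not discriminate cleanly between the equatorial and the axial ester, or may run on to the diol.
Fallback (hydrolytic instead of reductive discrimination): setting out from diester 23, the exposed equatorial ester alone is hydrolysed with Me3SnOH (ClCH2CH2Cl, 80 °C) to the half acid F7, the axial ester being shielded from attack at its carbonyl. BH3·SMe2 then reduces the free acid in the presence of that ester, and the route is rejoined at alcohol 24.

3. Step 16 (Wittig coupling). Olefination at the α-branched aldehyde flanked by quaternary C10 and the C8 silyl ether may be slower than enolisation by the ylide, leading to loss of silanol across C8–C9 or to recovered material.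
Fallback (carbonyl addition and deoxygenation instead of olefination): setting out from iodide 19, iodine–lithium exchange (t-BuLi, Et2O, −78 °C) and transmetalation with anhydrous CeCl3 give a weakly basic organocerium reagent that should add to aldehyde 14 without touching the esters, giving the C11 carbinol F8 (both C11 epimers are usable). Thioacylation with 1,1′-thiocarbonyldiimidazole gives the thiocarbonyl derivative F9, and Bu3SnH/AIBN removes the oxygen to give the C11-deoxy Δ6 compound F10. Hydrogenation over PtO2 as in step 17 rejoins the route at 23.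

**Further compounds**

F1 | step 8 | (R)-4-benzyl-3-[(E)-6-chloro-3-methylhex-2-enoyl]oxazolidin-2-one | O=C(/C=C(\C)CCCCl)N1[C@H](Cc2ccccc2)COC1=O
F2 | step 8 | (R)-4-benzyl-3-[(E)-6-iodo-3-methylhex-2-enoyl]oxazolidin-2-one | O=C(/C=C(\C)CCCI)N1[C@H](Cc2ccccc2)COC1=O
F3 | step 8 | dimethyl 2-allyl-2-{(E)-6-[(R)-4-benzyl-2-oxooxazolidin-3-yl]-4-methyl-6-oxohex-4-enyl}malonate | C=CCC(CCC/C(C)=C/C(=O)N1[C@H](Cc2ccccc2)COC1=O)(C(=O)OC)C(=O)OC
F4 | step 8 | dimethyl 2-[(E)-4-oxobut-2-enyl]-2-{(E)-6-[(R)-4-benzyl-2-oxooxazolidin-3-yl]-4-methyl-6-oxohex-4-enyl}malonate | O=C/C=C/CC(CCC/C(C)=C/C(=O)N1[C@H](Cc2ccccc2)COC1=O)(C(=O)OC)C(=O)OC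
F5 | step 8 | dimethyl 2-[(1E,3E)-4-(tert-butyldimethylsilyloxy)buta-1,3-dienyl]-2-{(E)-6-[(R)-4-benzyl-2-oxooxazolidin-3-yl]-4-methyl-6-oxohex-4-enyl}malonate | COC(=O)C(/C=C/C=C/O[Si](C)(C)C(C)(C)C)(CCC/C(C)=C/C(=O)N1[C@H](Cc2ccccc2)COC1=O)C(=O)OC
F6 | step 8 | auxiliary adduct: trans-fused Δ6-octalin of 12 with an (R)-4-benzyl-2-oxooxazolidin-3-yl carbonyl group on C9 | CC(C)(C)[Si](C)(C)O[C@@H]1C=C[C@H]2[C@@](C)(CCCC2(C(=O)OC)C(=O)OC)[C@@H]1C(=O)N3[C@H](Cc4ccccc4)COC3=O
F7 | step 18 | half acid: C4 equatorial CO2H, axial CO2Me (otherwise as 23) | CC(C)(C)[Si](C)(C)O[C@@H]1CC[C@H]2[C@@](C)(CCC[C@@]2(C(=O)O)C(=O)OC)[C@@H]1CC[C@@H](C)CCO[Si](c3ccccc3)(c4ccccc4)C(C)(C)C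
F8 | step 16 | C11 carbinol (both C11 epimers) from addition of the C12–C15 organocerium reagent to 14 | CC(C)(C)[Si](C)(C)O[C@@H]1C=C[C@H]2[C@@](C)(CCCC2(C(=O)OC)C(=O)OC)[C@@H]1C(O)C[C@@H](C)CCO[Si](c3ccccc3)(c4ccccc4)C(C)(C)C
F9 | step 16 | C11 O-(imidazol-1-ylthiocarbonyl) derivative of F8 | CC(C)(C)[Si](C)(C)O[C@@H]1C=C[C@H]2[C@@](C)(CCCC2(C(=O)OC)C(=O)OC)[C@@H]1C(OC(=S)n3ccnc3)C[C@@H](C)CCO[Si](c4ccccc4)(c5ccccc5)C(C)(C)C
F10 | step 16 | C11-deoxy compound with C6=C7 still in place (saturated C11–C15 chain) | CC(C)(C)[Si](C)(C)O[C@@H]1C=C[C@H]2[C@@](C)(CCCC2(C(=O)OC)C(=O)OC)[C@@H]1CC[C@@H](C)CCO[Si](c3ccccc3)(c4ccccc4)C(C)(C)C
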